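The locants follow the heavy-atom order of the target SMILES. Both ring ether oxygens end on methyl-bearing quaternary carbons whose neighbours are oxygenated methines: O17 on C18 beside C10 in the pyran, and O9 on C7 beside C22 in the bridged oxepane. That pattern is unravelled to two trisubstituted epoxides. In one acid-triggered operation the C14 hydroxyl attacks C18, and the C10 hydroxyl thus freed attacks C7. This closes both heterocycles, inverts C18 and C7, and unveils C22–OH. The precursor is a cis-4,5-disubstituted 1-methylcyclohexene oxide. It bears a C5 silyl ether and a side chain with a Z-derived C18–C10 epoxide, the (12S)-bromide and the free C14 alcohol.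

Key step: step 16

Remarks on the chemistry (assumptions and design points)
* The target locants (C1 to O23) are used for all intermediates.
* O9 and C20 are cis on the pyran. With inversion at C18, this requires an epoxide in which C20 and C11 are cis, so the C18=C10 alkene must be Z.
* Read as reagent-controlled epoxidations, 10S and 22R call for opposite enantiomers of a fructose-derived ketone. In addition, 1,3-allylic strain holds H20 in the alkene plane, and the C5 branch then lies on the alkene face that must be oxidised.
* Both epoxides are therefore placed by substrate control. The side-chain oxygen is delivered from C5–OH. The ring alkene is made by metathesis only afterwards and is epoxidised anti to its substituents.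
* The bromide is introduced after the olefination, because a C10 carbanion would expel a C12 bromide to form a cyclopropane.
* The free bromohydrin never meets base, which would close it to the epoxide.
* The C5 group of the precursor is a silyl ether, because it has to be attached in the presence of an epoxide and a bromohydrin.
* Assumption: aldehyde 5 is used as a dried CH2Cl2 solution. The minor enantiomer of the epoxy sulfone ends up as a diastereomer after the coupling and is removed by chromatography.

Step 1
Reactants: 1 (4R)-4-benzyl-1,3-oxazolidin-2-one; 2 pent-4-enoyl chloride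
Product: 3 (4R)-4-benzyl-3-(pent-4-enoyl)-1,3-oxazolidin-2-one
Conditions: Et3N, DMAP (cat.), CH2Cl2, 0 °C → rt
Reagents that add atoms: none
Why: DMAP-catalysed N-acylation of the oxazolidinone by the acid chloride, in which no stereocentre is touched.

Step 2
Reactants: 4 3-methylbut-3-en-1-ol
Product: 5 3-methylbut-3-enal
Conditions: Dess–Martin periodinane, CH2Cl2, 0 °C → rt
Reagents that add atoms: none
Why: Dess–Martin oxidation runs without base, which should keep the β,γ-unsaturated aldehyde from moving into conjugation.

Step 3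
Reactants: 3 N-pentenoyl oxazolidinone; 5 3-methylbut-3-enal
Product: 7 (4R)-4-benzyl-3-[(2R,3S)-3-hydroxy-5-methyl-2-(prop-2-en-1-yl)hex-5-enoyl]-1,3-oxazolidin-2-one, via dibutylboron Z-enolate 6 (not isolated)
Conditions: Bu2BOTf, Et3N, CH2Cl2, −78 → 0 °C; 5, −78 → 0 °C; then pH 7 buffer, MeOH, 30% H2O2, 0 °C
Reagents that add atoms: none
Why: Evans syn-aldol reaction, in which the (Z)-boron enolate reacts through a chair Zimmerman–Traxler transition state on the face away from the benzyl group and thereby sets 20R and 5S (syn in the chain, cis on the later ring).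

Step 4
Reactants: 7 aldol adduct
Product: 8 (2R,3S)-3-hydroxy-N-methoxy-N,5-dimethyl-2-(prop-2-en-1-yl)hex-5-enamide
Conditions: MeONHMe·HCl, Me3Al, CH2Cl2, −20 → 0 °C
Reagents that add atoms: N,O-dimethylhydroxylamine hydrochloride, CNOC.Cl
Why: Aluminium amide transamination to the Weinreb amide, assisted by the free β-hydroxyl, releases the auxiliary without disturbing C20 or C5.

Step 5
Reactants: 8 hydroxy Weinreb amide
Product: 9 (2R,3S)-N-methoxy-N,5-dimethyl-2-(prop-2-en-1-yl)-3-(triethylsilyloxy)hex-5-enamide
Conditions: Et3SiCl, imidazole, CH2Cl2, 0 °C → rt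
Reagents that add atoms: chlorotriethylsilane, CC[Si](Cl)(CC)CC
Why: Silylation of the secondary alcohol blocks retro-aldol and alkoxide chemistry in the two basic steps that follow and gives a group that mild acid removes later.

Step 6
Reactants: 9 silylated Weinreb amide
Product: 10 (3R,4S)-6-methyl-3-(prop-2-en-1-yl)-4-(triethylsilyloxy)hept-6-en-2-one
Conditions: MeMgBr, THF, −20 → 0 °C
Reagents that add atoms: methylmagnesium bromide, C[Mg]Br
Why: Grignard addition to a Weinreb amide stops at the chelated tetrahedral adduct, so the quench should release only the methyl ketone (C19 installed) with C20 intact.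

Step 7
Reactants: 11 5-bromo-2-methylpent-2-ene; 12 1-methyl-1H-tetrazole-5-thiol
Product: 13 1-methyl-5-[(4-methylpent-3-en-1-yl)sulfanyl]-1H-tetrazole
Conditions: K2CO3, acetone, rt
Reagents that add atoms: none
Why: SN2 alkylation of the soft thiolate at the primary bromide.

Step 8
Reactants: 13 sulfide
Product: 14 1-methyl-5-[(4-methylpent-3-en-1-yl)sulfonyl]-1H-tetrazole
Conditions: (NH4)6Mo7O24·4H2O (cat.), 30% H2O2, EtOH, 0 °C → rt
Reagents that add atoms: hydrogen peroxide, OO
Why: Molybdate-catalysed peroxide oxidation of a sulfide to the sulfone is faster than epoxidation of an isolated trisubstituted alkene.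

Step 9
Reactants: 14 alkenyl sulfone
Product: 15 5-({2-[(2R)-3,3-dimethyloxiran-2-yl]ethyl}sulfonyl)-1-methyl-1H-tetrazole
Conditions: D-fructose-derived ketone catalyst (0.3 equiv), KHSO5 (Oxone, 2KHSO5·KHSO4·K2SO4), K2CO3, Bu4NHSO4, Na2B4O7/Na2EDTA buffer, MeCN–CH2(OMe)2–H2O, 0 °C
Reagents that add atoms: potassium peroxymonosulfate, [K+].[O-]S(=O)(=O)OO
Why: Shi epoxidation, in which the chiral dioxirane meets the trisubstituted alkene in a spiro transition state with the alkene hydrogen in the crowded quadrant, which should set 12R.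

Step 10
Reactants: 10 methyl ketone; 15 epoxy sulfone
Product: 16 (3R)-2,2-dimethyl-3-[(2Z,4S,5S)-3,7-dimethyl-4-(prop-2-en-1-yl)-5-(triethylsilyloxy)octa-2,7-dien-1-yl]oxirane
Conditions: LiN(SiMe3)2 added to 10 + 15, THF, −78 °C → rt
Reagents that add atoms: none
Why: Julia–Kocienski olefination, in which 1-methyltetrazolyl sulfones add to α-branched methyl ketones under kinetic control (lithium, THF, low temperature) so that Smiles transfer and anti elimination place the new chain cis to the larger ketone substituent and should give the (Z)-C18=C10 alkene, while adding the base last keeps the C10 carbanion too short-lived to attack the hindered C12 epoxide carbon.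

Step 11
Reactants: 16 (Z)-alkene epoxide
Product: 18 (3S,5Z,7S,8S)-3-bromo-2,6,10-trimethyl-7-(prop-2-en-1-yl)undeca-5,10-diene-2,8-diol, via bromohydrin triethylsilyl ether 17 (not isolated)
Conditions: Li2NiBr4, THF, 0 °C → rt; then 1 M aq. HCl, 0 °C → rt
Reagents that add atoms: dilithium tetrabromonickelate, [Li+].[Li+].[Ni+2].[Br-].[Br-].[Br-].[Br-]
Why: Regioselective halohydrin formation, in which soft bromide opens the epoxide in an SN2 manner at the less substituted C12 under near-neutral conditions (12R inverted to 12S, tertiary C14–OH released), after which dilute acid in the same flask hydrolyses the triethylsilyl ether.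

Step 12
Reactants: 18 bromohydrin diol
Product: 19 (5S,20R,18R,10S,12S)-epoxy diol, that is 18 with the C18=C10 alkene turned into the epoxide on the face of the C5 branch
Conditions: VO(acac)2 (5 mol%), t-BuOOH (1.1 equiv, decane), CH2Cl2, 0 °C
Reagents that add atoms: tert-butyl hydroperoxide, CC(C)(C)OO
Why: Vanadium-catalysed hydroxyl-directed epoxidation of a homoallylic alcohol, in which 1,3-allylic strain between C11 and the C20 substituents holds H20 in the alkene plane so that C5 and its vanadium-bound peroxide lie over one face only (sets 18R and 10S), while the less electron-rich 1,1-disubstituted and monosubstituted alkenes should react more slowly and the neutral medium spares the bromohydrin.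

Step 13
Reactants: 19 epoxy diol
Product: 20 5-O-tert-butyldimethylsilyl ether of 19
Conditions: TBSOTf (1.1 equiv), 2,6-lutidine, CH2Cl2, −78 °C
Reagents that add atoms: tert-butyldimethylsilyl triflate, CC(C)(C)[Si](C)(C)OS(=O)(=O)C(F)(F)F
Why: Silyl triflate with a hindered pyridine base silylates the secondary C5–OH faster than the tertiary C14–OH at low temperature, in a medium neither acidic enough to open the epoxide nor basic enough to close the bromohydrin, and installs a non-participating group.

Step 14
Reactants: 20 silyl ether diene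
Product: 21 (5S,20R,18R,10S,12S)-cyclohexene, a 1-methylcyclohexene (C7=C22) with cis C5–OTBS and C20 epoxy bromohydrin side chain
Conditions: second-generation Grubbs catalyst (H2IMes)(PCy3)Cl2Ru=CHPh (3 mol%), CH2Cl2, 40 °C
Reagents that add atoms: none
Why: Ring-closing metathesis of the monosubstituted and the 1,1-disubstituted alkene forms the six-membered ring with the trisubstituted C7=C22 alkene and loses ethene, with epoxide, bromide and alcohol as spectators.

Step 15
Reactants: 21 cyclohexene
Product: 22 (5S,7S,22R,20R,18R,10S,12S)-bis-epoxide bromohydrin with C5–OTBS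
Conditions: dimethyldioxirane (acetone solution), CH2Cl2, −20 °C
Reagents that add atoms: dimethyldioxirane, CC1(C)OO1
Why: Dioxirane epoxidation under neutral conditions with only acetone as by-product; in either half-chair one of the two cis substituents at C5 and C20 is axial on the same face, so oxygen should arrive anti to both and set 7S and 22R.

Step 16
Reactants: 22 bis-epoxide bromohydrin
Product: 24 5-O-TBS deacetyl target (5S,7R,10S,12S,18S,20R,22R), via pyran epoxy alcohol 23 (not isolated)
Conditions: (+)-10-camphorsulfonic acid (0.2 equiv), CH2Cl2, −20 → 0 °C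
Reagents that add atoms: none
Why: Protonation of the C18–C10 epoxide lets O17 attack C18 from the rear to give 23, whose C10 hydroxyl, carried over the ring once the C20 side chain turns axial, attacks C7 of the protonated C7–C22 epoxide opposite its oxygen and sets C22–OH free. The closest known reaction type is the acid-promoted, alkyl-directed endo-selective epoxide-opening cascade of polyepoxy alcohols, and the second event mirrors the acid cyclisation of α-terpineol oxide to 2-hydroxy-1,8-cineole. The pyran closes in the 6-endo-tet mode and the oxepane in a transannular 7-endo-tet mode across a boat cyclohexane, which gives the 2-oxabicyclo[3.2.2]nonane core. Both openings are SN2-like with inversion, so 18S follows from the 18R epoxide carbon laid down in step 12 and 7R from the 7S epoxide carbon laid down in step 15, while C10, C22, C12, C5 and C20 keep their bonds. The step needs attack at C18 instead of C10 (5-exo) and at C7 instead of C22 (6-exo); the methyl groups C19 and C8 make the tertiary carbons the sites of greatest positive charge under acid, the non-nucleophilic medium offers no external trap, and the rear of C7 points to the face on which the side chain sits. The C5 silyl ether cannot take part, unlike an ester carbonyl, which would sit 1,3-diaxial to C7.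

Step 17
Reactants: 24 cascade product
Product: 25 22-O-chloroacetate of 24
Conditions: (ClCH2CO)2O, DMAP (cat.), pyridine, 0 °C → rt
Reagents that add atoms: chloroacetic anhydride, O=C(CCl)OC(=O)CCl
Why: DMAP-catalysed acylation of the only free hydroxyl gives a temporary ester that tolerates fluoride and acid and can later be removed beside an acetate.

Step 18
Reactants: 25 chloroacetate silyl ether
Product: 26 C5 alcohol 22-O-chloroacetate
Conditions: HF·pyridine, THF, 0 °C → rt
Reagents that add atoms: none
Why: Fluoride-driven desilylation under mildly acidic conditions leaves the chloroacetate, the tertiary ethers and the secondary bromide untouched.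

Step 19
Reactants: 26 C5 alcohol
Product: 27 5-O-acetate 22-O-chloroacetate
Conditions: Ac2O, DMAP (cat.), pyridine, rt
Reagents that add atoms: acetic anhydride, CC(=O)OC(C)=O
Why: DMAP-catalysed acetylation of the single free secondary alcohol at C5.

Step 20
Reactants: 27 mixed diester
Product: 28 target CNP0247588.2
Conditions: thiourea, pyridine–EtOH, 60 °C
Reagents that add atoms: none
Why: Chemoselective dechloroacetylation, in which sulfur is alkylated at the CH2Cl carbon and intramolecular acyl transfer then releases C22–OH, a path that is closed to the C5 acetate.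

Compound list
1 | (4R)-4-benzyl-1,3-oxazolidin-2-one | O=C1N[C@H](Cc2ccccc2)CO1 | starting material
2 | pent-4-enoyl chloride | C=CCCC(=O)Cl | starting material
3 | (4R)-4-benzyl-3-(pent-4-enoyl)-1,3-oxazolidin-2-one | O=C1N(C(=O)CCC=C)[C@H](Cc2ccccc2)CO1 | intermediate
4 | 3-methylbut-3-en-1-ol | C=C(C)CCO | starting material
5 | 3-methylbut-3-enal | C=C(C)CC=O | intermediate
6 | dibutylboron (Z)-enolate of 3 | O=C1N(/C(OB(CCCC)CCCC)=C/CC=C)[C@H](Cc2ccccc2)CO1 | intermediate
7 | (4R)-4-benzyl-3-[(2R,3S)-3-hydroxy-5-methyl-2-(prop-2-en-1-yl)hex-5-enoyl]-1,3-oxazolidin-2-one (20R,5S) | O=C1N(C(=O)[C@H](CC=C)[C@@H](O)CC(C)=C)[C@H](Cc2ccccc2)CO1 | intermediate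
8 | (2R,3S)-3-hydroxy-N-methoxy-N,5-dimethyl-2-(prop-2-en-1-yl)hex-5-enamide | CON(C)C(=O)[C@H](CC=C)[C@@H](O)CC(C)=C | intermediate
9 | (2R,3S)-N-methoxy-N,5-dimethyl-2-(prop-2-en-1-yl)-3-(triethylsilyloxy)hex-5-enamide | CON(C)C(=O)[C@H](CC=C)[C@@H](O[Si](CC)(CC)CC)CC(C)=C | intermediate
10 | (3R,4S)-6-methyl-3-(prop-2-en-1-yl)-4-(triethylsilyloxy)hept-6-en-2-one | CC(=O)[C@H](CC=C)[C@@H](O[Si](CC)(CC)CC)CC(C)=C | intermediate
11 | 5-bromo-2-methylpent-2-ene | CC(C)=CCCBr | starting material
12 | 1-methyl-1H-tetrazole-5-thiol | Cn1nnnc1S | starting material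
13 | 1-methyl-5-[(4-methylpent-3-en-1-yl)sulfanyl]-1H-tetrazole | Cn1nnnc1SCCC=C(C)C | intermediate
14 | 1-methyl-5-[(4-methylpent-3-en-1-yl)sulfonyl]-1H-tetrazole | Cn1nnnc1S(=O)(=O)CCC=C(C)C | intermediate
15 | 5-({2-[(2R)-3,3-dimethyloxiran-2-yl]ethyl}sulfonyl)-1-methyl-1H-tetrazole (12R) | Cn1nnnc1S(=O)(=O)CC[C@H]2OC2(C)C | intermediate
16 | (3R)-2,2-dimethyl-3-[(2Z,4S,5S)-3,7-dimethyl-4-(prop-2-en-1-yl)-5-(triethylsilyloxy)octa-2,7-dien-1-yl]oxirane (5S,20S,12R,18Z) | C/C(=C/C[C@H]1OC1(C)C)[C@H](CC=C)[C@@H](O[Si](CC)(CC)CC)CC(C)=C | intermediate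
17 | (3S,5Z,7S,8S)-3-bromo-2,6,10-trimethyl-7-(prop-2-en-1-yl)-8-(triethylsilyloxy)undeca-5,10-dien-2-ol | C/C(=C/C[C@H](Br)C(C)(C)O)[C@H](CC=C)[C@@H](O[Si](CC)(CC)CC)CC(C)=C | intermediate
18 | (3S,5Z,7S,8S)-3-bromo-2,6,10-trimethyl-7-(prop-2-en-1-yl)undeca-5,10-diene-2,8-diol (12S,18Z,20S,5S) | C/C(=C/C[C@H](Br)C(C)(C)O)[C@H](CC=C)[C@@H](O)CC(C)=C | intermediate
19 | open-chain epoxy diol (5S,20R,18R,10S,12S): C18–C10 epoxide with C20 and C11 cis, free C5–OH and C14–OH, allyl on C20, methallyl on C5 | C=C(C)C[C@H](O)[C@@H](CC=C)[C@@]1(C)O[C@H]1C[C@H](Br)C(C)(C)O | intermediate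
20 | 5-O-TBS ether of 19 | C=C(C)C[C@H](O[Si](C)(C)C(C)(C)C)[C@@H](CC=C)[C@@]1(C)O[C@H]1C[C@H](Br)C(C)(C)O | intermediate
21 | cyclohexene (5S,20R,18R,10S,12S): C7=C22 alkene, cis C5–OTBS and C20 side chain with C18–C10 epoxide, C12–Br, C14–OH | CC(C)(C)[Si](C)(C)O[C@H]1CC(C)=CC[C@H]1[C@@]2(C)O[C@H]2C[C@H](Br)C(C)(C)O | intermediate
22 | bis-epoxide bromohydrin, C5 TBS ether (5S,7S,22R,20R,18R,10S,12S): ring epoxide anti to the C5 and C20 substituents | CC(C)(C)[Si](C)(C)O[C@H]1C[C@]2(C)O[C@@H]2C[C@H]1[C@@]3(C)O[C@H]3C[C@H](Br)C(C)(C)O | intermediate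
23 | pyran epoxy alcohol (18S,10S,12S,7S,22R,5S,20R): bromopyran closed, C10–OH free, ring epoxide intact | CC(C)(C)[Si](C)(C)O[C@H]1C[C@]2(C)O[C@@H]2C[C@H]1[C@]3(C)OC(C)(C)[C@@H](Br)C[C@@H]3O | intermediate
24 | 5-O-TBS deacetyl target (5S,7R,10S,12S,18S,20R,22R) | CC(C)(C)[Si](C)(C)O[C@H]1C[C@@]2(C)O[C@H]3C[C@H](Br)C(C)(C)O[C@@]3(C)[C@@H]1C[C@H]2O | intermediate
25 | 22-O-chloroacetate of 24 | CC(C)(C)[Si](C)(C)O[C@H]1C[C@@]2(C)O[C@H]3C[C@H](Br)C(C)(C)O[C@@]3(C)[C@@H]1C[C@H]2OC(=O)CCl | intermediate
26 | C5 alcohol 22-O-chloroacetate | O[C@H]1C[C@@]2(C)O[C@H]3C[C@H](Br)C(C)(C)O[C@@]3(C)[C@@H]1C[C@H]2OC(=O)CCl | intermediate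
27 | 5-O-acetate 22-O-chloroacetate | CC(=O)O[C@H]1C[C@@]2(C)O[C@H]3C[C@H](Br)C(C)(C)O[C@@]3(C)[C@@H]1C[C@H]2OC(=O)CCl | intermediate
28 | CNP0247588.2 (5S,7R,10S,12S,18S,20R,22R) | CC(=O)O[C@H]1C[C@@]2(C)O[C@H]3C[C@H](Br)C(C)(C)O[C@@]3(C)[C@@H]1C[C@H]2O | target

Total step count: 20
Longest linear sequence: 16 steps (steps 1, 3 to 6 and 10 to 20)

Steps most likely to fail

1. Step 16.
   * What may go wrong: O17 may attack C10, or the C10 hydroxyl may attack C22. Hydride or alkyl shifts in a protonated epoxide before capture would also divert the cascade.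
   * Fallback: the two ring closures are run as separate operations. Setting out from 21, which holds only the side-chain epoxide, camphorsulfonic acid in CH2Cl2 should close the pyran alone to the pyran alkenol F1. Dimethyldioxirane then epoxidises the ring alkene anti to the C5 and C20 substituents to give 23, now isolated. A separate acid treatment of 23 closes the oxepane, and the route is rejoined at 24. Each closure then meets a single electrophile and can be tuned by itself.

2. Step 10.
   * What may go wrong: Z selectivity may erode during the addition and Smiles sequence. The ketone may be enolised, or the C10 carbanion may attack the C12 epoxide carbon.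
   * Fallback: the geometry is taken from a stereospecific syn-carbocupration.
     * Setting out from 9, i-Bu2AlH gives the aldehyde F2.
     * CBr4/PPh3 (Corey–Fuchs) gives the dibromoalkene F3.
     * n-BuLi followed by ClCO2Me gives the ynoate F4.
     * Me2CuLi at −78 °C adds methyl and copper to the same side of the triple bond, so protonation should give the (Z)-enoate F5.
     * i-Bu2AlH gives the (Z)-allylic alcohol F6, and CBr4/PPh3 gives the allylic bromide F7.
     * CuI-catalysed coupling with 2-methylprop-1-enylmagnesium bromide gives the skipped tetraene F8.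
     * The unhindered isopropylidene end of F8 should be epoxidised first by the D-fructose-derived ketone and KHSO5, and the route is rejoined at 16.

3. Step 12.
   * What may go wrong: the methallyl alkene may be epoxidised in competition. The C14 hydroxyl may also attack the fresh epoxide on the Lewis acidic vanadium centre.
   * Fallback: delivery from the hydroxyl is replaced by reagent control on a fully masked substrate. Setting out from 18, Et3SiOTf and 2,6-lutidine give the bis(triethylsilyl) ether F9, which tolerates a basic buffer. Shi epoxidation with the L-fructose-derived enantiomer of the ketone of step 9 (KHSO5, K2CO3) should oxidise only the trisubstituted alkene in the 10S sense, giving the epoxide F10. Buffered HF·pyridine removes both silyl groups, and the route is rejoined at 19.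

Further compounds
F1 | step 16 | pyran alkenol (bromopyran closed, C10–OH free, C7=C22 alkene, C5–OTBS) | CC(C)(C)[Si](C)(C)O[C@H]1CC(C)=CC[C@H]1[C@]2(C)OC(C)(C)[C@@H](Br)C[C@@H]2O
F2 | step 10 | (2R,3S)-5-methyl-2-(prop-2-en-1-yl)-3-(triethylsilyloxy)hex-5-enal | O=C[C@H](CC=C)[C@@H](O[Si](CC)(CC)CC)CC(C)=C
F3 | step 10 | 1,1-dibromoalkene from F2 | BrC(Br)=C[C@H](CC=C)[C@@H](O[Si](CC)(CC)CC)CC(C)=C
F4 | step 10 | methyl ynoate (C18≡C10–C11O2Me) | COC(=O)C#C[C@H](CC=C)[C@@H](O[Si](CC)(CC)CC)CC(C)=C
F5 | step 10 | methyl (Z)-enoate (C20 cis to C11) | COC(=O)/C=C(/C)[C@H](CC=C)[C@@H](O[Si](CC)(CC)CC)CC(C)=C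
F6 | step 10 | (Z)-allylic alcohol | OC/C=C(/C)[C@H](CC=C)[C@@H](O[Si](CC)(CC)CC)CC(C)=C
F7 | step 10 | (Z)-allylic bromide | BrC/C=C(/C)[C@H](CC=C)[C@@H](O[Si](CC)(CC)CC)CC(C)=C
F8 | step 10 | skipped tetraene (C12=C14 isopropylidene end) | CC(C)=CC/C=C(/C)[C@H](CC=C)[C@@H](O[Si](CC)(CC)CC)CC(C)=C
F9 | step 12 | 5,14-bis(triethylsilyl) ether of 18 | C/C(=C/C[C@H](Br)C(C)(C)O[Si](CC)(CC)CC)[C@H](CC=C)[C@@H](O[Si](CC)(CC)CC)CC(C)=C
F10 | step 12 | 5,14-bis(triethylsilyl) ether of 19 | C=C(C)C[C@H](O[Si](CC)(CC)CC)[C@@H](CC=C)[C@@]1(C)O[C@H]1C[C@H](Br)C(C)(C)O[Si](CC)(CC)CC
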